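The numbers of this flask come from no measurement; the rest is arithmetic.

Charge 5.0 × 10⁻⁴ M of starting material with 0.700 equiv of reagent, and choose whether to dry the solvent before the next run.

    starting material + reagent → target (k1 = 540 M⁻¹ s⁻¹)
    2 reagent → side product (k2 = 350 M⁻¹ s⁻¹)
    starting material + protic impurity → quenched substrate (k3 = 570 M⁻¹ s⁻¹)
    target ⇌ isomer of the product (K4 = 0.58, k4 = 0.28 s⁻¹)

all flasks: starting material 5.0 × 10⁻⁴ M; reagent 0.700 equiv; time 10 s
- south: protic impurity 0.0600 mM
- north: protic impurity 0.100 mM
- south-west: protic impurity 0.150 mM
- north-east: protic impurity 0.250 mM

- for a step with 2 of a species take k times the square, and two of it per event
- "hardly changes" means that all values lie within two and a half points (for a concentration: within two and a half percent of the largest)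
- run time (south): 10 s

1. amount of target at the end, in percent of the starting material charged for south, north, south-west, north-east, in this order
2. the course of these numbers from the first flask to the last (hardly changes / falls all the way / falls, then rises / rises, then falls / rises all the way)

Reagent is the limiting reagent, so reckon first how it divides. Divide its use in step 1 by its use in step 2, and time drops out: k1·c(starting material) / (2·k2·c(reagent)). Call this the reagent split. At the charge it is 1.10, and south and north-east start from this same value, since c(protic impurity) does not stand in it.

Hold the split at that value and let the whole reagent charge turn over: 52.4% of it goes to step 1, which makes 36.7% of the starting material into target and isomer together. Step 4 relaxes in 0.909 s, shorter than the run of 10 s, so divide by 1.58. That gives 23.2% target.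

The impurity acts by lowering c(starting material), and with it the split. Its reach differs: the charge of protic impurity equals 12.0% of the starting material in south and 50.0% in north-east. So expect target near my figure, falling as the impurity rises. On this reckoning, dry the solvent before the next run.

The forecast gives 26.2%, 25.4%, 24.4% and 22.7%, so falls all the way, on the ground that “more impurity lowers this steadily by removing starting material”. Its south value stands above my single level.

The flasks give 26.2%, 25.6%, 24.8% and 23.1%: falls all the way, by 3.1 percentage points in total. From 1.10 at the charge, the split in south has climbed to 6.2 at 10.0 s, with 49.4% of the starting material and 8.80% of the reagent still there. North-east, with 27.4% of its starting material and 12.7% of its reagent at that time, stands lower than south on the same ratio, at 2.37.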